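**Retrosynthetic overview**
- The target comes from BBr3 demethylation of its 6,7-dimethoxy ether.
- The 2-pyranone-6-carboxylic acid ring is made last, by intradiol oxidative cleavage of a pendant 2,3-dihydroxy-4-methoxyphenyl ring and relactonisation with loss of MeOH.
- The C1–aryl bond and both stereocentres come from an enantioselective dearomative 1,4-addition of an aryllithium to the C2v-symmetric di-tert-butyl 6,7-dimethoxynaphthalene-2,3-dicarboxylate, followed by thermodynamic protonation at C2.
- The naphthalene diester comes from 4,5-dimethoxyphthalaldehyde and di-tert-butyl maleate (Wittig/aldol benzannulation); the aryllithium comes from 3-methoxycatechol (MOM protection, ortho-lithiation).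
- Ring order: the second naphthalene ring is built first, then dearomatised to the 1,2-dihydronaphthalene, and the pyranone is formed last.

Assumption: 1, 3 and 4 are bought. The facial sense of the chiral diether in step 3 is not known in advance for this substrate, so the route is written for the ligand enantiomer that gives the (1R,2R) adduct (checked on 10 or 11).

**Step 1**
Reactants: 1 3-methoxycatechol (3-methoxybenzene-1,2-diol)
Product: 2 1-methoxy-2,3-bis(methoxymethoxy)benzene
Conditions: NaH (2.2 equiv), MOMCl (2.2 equiv), DMF, 0 °C → rt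
Reagents that add atoms: chloromethyl methyl ether (MOMCl), COCCl
Why: Williamson-type O-alkylation of both phenoxides (MOM protection) gives acid-labile ethers that later act as the ortho-directing group; no stereocentre.

**Step 2**
Reactants: 3 4,5-dimethoxyphthalaldehyde; 4 di-tert-butyl maleate
Product: 7 di-tert-butyl 6,7-dimethoxynaphthalene-2,3-dicarboxylate, via phosphorus ylide 5 (not isolated), via arylidene succinate 6 (not isolated)
Conditions: PBu3 (1.1 equiv), CH2Cl2, 0 °C; then DBU (0.5 equiv), rt
Reagents that add atoms: none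
Why: Phosphine conjugate addition and proton shift give the succinate ylide, Wittig olefination of one aldehyde gives the (E)-arylidene succinate, and DBU closes the ring by intramolecular Knoevenagel-type aldol condensation driven by aromatisation (phosphine-mediated Wittig/aldol benzannulation of o-dialdehydes); no stereocentre.

**Step 3**
Reactants: 2 1-methoxy-2,3-bis(methoxymethoxy)benzene; 7 di-tert-butyl 6,7-dimethoxynaphthalene-2,3-dicarboxylate
Product: 10 di-tert-butyl (1R,2R)-1-[4-methoxy-2,3-bis(methoxymethoxy)phenyl]-6,7-dimethoxy-1,2-dihydronaphthalene-2,3-dicarboxylate, via aryllithium 8 (not isolated), via lithium enolate 9 (not isolated)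
Conditions: 2 (1.5 equiv), n-BuLi (1.45 equiv), Et2O, 0 °C; threo-1,2-dimethoxy-1,2-diphenylethane (1.8 equiv, the enantiomer that delivers 1R in 10), toluene, −78 °C; 7 (1.0 equiv), −78 → −45 °C; t-BuOH (2 equiv), KOt-Bu (0.1 equiv), −20 → 0 °C; AcOH
Reagents that add atoms: none
Why: Proposed new method: OMOM-directed ortho-lithiation gives 8, whose chiral diether complex should add 1,4 to one of the two homotopic ester-activated positions (C1/C4) of the symmetric naphthalene, since the mutually twisted, hindered tert-butyl esters disfavour carbonyl attack and the extended ester enolate 9 pays for the lost aromaticity, so C1 is set (R) by ligand control; t-BuOH/cat. KOt-Bu then protonates and equilibrates the acidic C2–H to the pseudo-diaxial trans (2R) isomer under thermodynamic control; the closest known reactions are chiral-diether-mediated aryllithium conjugate additions to hindered aryl (BHA) naphthoates (Tomioka type) and Meyers aryllithium additions to naphthyl oxazolines.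

**Step 4**
Reactants: 10 di-tert-butyl (1R,2R)-1-[4-methoxy-2,3-bis(methoxymethoxy)phenyl]-6,7-dimethoxy-1,2-dihydronaphthalene-2,3-dicarboxylate
Product: 11 (1R,2R)-1-(2,3-dihydroxy-4-methoxyphenyl)-6,7-dimethoxy-1,2-dihydronaphthalene-2,3-dicarboxylic acid
Conditions: TFA/H2O (9:1), 0 °C → rt, Ar
Reagents that add atoms: none
Why: Acidolysis removes both tert-butyl esters (as isobutene) and hydrolyses both MOM acetals while the three methyl ethers stay, which leaves the pendant ring as the only free catechol; the stereocentres are not enolised in acid and the trans-diaxial arrangement keeps the 2'-OH from lactonising onto the C2 acid.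

**Step 5**
Reactants: 11 (1R,2R)-1-(2,3-dihydroxy-4-methoxyphenyl)-6,7-dimethoxy-1,2-dihydronaphthalene-2,3-dicarboxylic acid
Product: 13 (1R,2R)-1-(6-carboxy-2-oxo-2H-pyran-3-yl)-6,7-dimethoxy-1,2-dihydronaphthalene-2,3-dicarboxylic acid, via methoxymuconic acid 12 (not isolated)
Conditions: AcOOH (2.0 equiv), Fe(OAc)3 (5 mol%), AcOH, 15 °C; then TFA, 50 °C
Reagents that add atoms: peracetic acid, CC(=O)OO; water, O
Why: Fe(III)-catalysed peracetic acid intradiol cleavage of a catechol to a cis,cis-muconic acid (Pandell-type oxidation) can only cut the C2'–C3' bond of the one free catechol, and in acid the Z-carboxyl adds to the protonated α-methoxy enol ether of 12 and MeOH is lost to give the 2-pyranone-6-carboxylic acid (acid lactonisation of 2-oxygenated muconic acids); C1 and C2 are not involved.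

**Step 6**
Reactants: 13 (1R,2R)-1-(6-carboxy-2-oxo-2H-pyran-3-yl)-6,7-dimethoxy-1,2-dihydronaphthalene-2,3-dicarboxylic acid
Product: 14 (1R,2R)-1-(6-carboxy-2-oxo-2H-pyran-3-yl)-6,7-dihydroxy-1,2-dihydronaphthalene-2,3-dicarboxylic acid (CNP0420981.1)
Conditions: BBr3 (8 equiv), CH2Cl2, −78 °C → rt; then H2O, 0 °C
Reagents that add atoms: none
Why: BBr3 cleavage of the two aryl methyl ethers (Lewis-acid demethylation) frees the catechol, while the carboxylic acids, the enol-lactone pyranone (no sp3 C–O to cleave) and the C3=C4 bond tolerate the reagent and the aqueous HBr work-up; no stereocentre is touched.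

**Compound list**
1 | 3-methoxycatechol | COc1cccc(O)c1O | starting material
2 | 1-methoxy-2,3-bis(methoxymethoxy)benzene | COCOc1cccc(OC)c1OCOC | intermediate
3 | 4,5-dimethoxyphthalaldehyde | COc1cc(C=O)c(C=O)cc1OC | starting material
4 | di-tert-butyl maleate | CC(C)(C)OC(=O)/C=C\C(=O)OC(C)(C)C | starting material
5 | di-tert-butyl 2-(tributyl-λ5-phosphanylidene)butanedioate (phosphorus ylide) | CCCCP(CCCC)(CCCC)=C(CC(=O)OC(C)(C)C)C(=O)OC(C)(C)C | intermediate
6 | di-tert-butyl (E)-2-(2-formyl-4,5-dimethoxybenzylidene)succinate | COc1cc(C=O)c(/C=C(\CC(=O)OC(C)(C)C)C(=O)OC(C)(C)C)cc1OC | intermediate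
7 | di-tert-butyl 6,7-dimethoxynaphthalene-2,3-dicarboxylate | COc1cc2cc(C(=O)OC(C)(C)C)c(C(=O)OC(C)(C)C)cc2cc1OC | intermediate
8 | [4-methoxy-2,3-bis(methoxymethoxy)phenyl]lithium | [Li]c1ccc(OC)c(OCOC)c1OCOC | intermediate
9 | lithium enolate of 10 at C2 ((1R)-configured, C3=C4 and exocyclic C2=C(OLi)Ot-Bu) | CC(C)(C)OC(=O)C1=Cc2cc(OC)c(OC)cc2[C@H](c2ccc(OC)c(OCOC)c2OCOC)C1=C(O[Li])OC(C)(C)C | intermediate
10 | di-tert-butyl (1R,2R)-1-[4-methoxy-2,3-bis(methoxymethoxy)phenyl]-6,7-dimethoxy-1,2-dihydronaphthalene-2,3-dicarboxylate | CC(C)(C)OC(=O)C1=Cc2cc(OC)c(OC)cc2[C@H](c2ccc(OC)c(OCOC)c2OCOC)[C@H]1C(=O)OC(C)(C)C | intermediate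
11 | (1R,2R)-1-(2,3-dihydroxy-4-methoxyphenyl)-6,7-dimethoxy-1,2-dihydronaphthalene-2,3-dicarboxylic acid | O=C(O)C1=Cc2cc(OC)c(OC)cc2[C@H](c2ccc(OC)c(O)c2O)[C@H]1C(=O)O | intermediate
12 | (2E,4Z)-5-[(1R,2R)-2,3-dicarboxy-6,7-dimethoxy-1,2-dihydronaphthalen-1-yl]-2-methoxyhexa-2,4-dienedioic acid | O=C(O)C1=Cc2cc(OC)c(OC)cc2[C@H](/C(C(=O)O)=C/C=C(/OC)C(=O)O)[C@H]1C(=O)O | intermediate
13 | (1R,2R)-1-(6-carboxy-2-oxo-2H-pyran-3-yl)-6,7-dimethoxy-1,2-dihydronaphthalene-2,3-dicarboxylic acid | O=C(O)C1=Cc2cc(OC)c(OC)cc2[C@H](c2ccc(C(=O)O)oc2=O)[C@H]1C(=O)O | intermediate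
14 | (1R,2R)-1-(6-carboxy-2-oxo-2H-pyran-3-yl)-6,7-dihydroxy-1,2-dihydronaphthalene-2,3-dicarboxylic acid | O=C(O)C1=Cc2cc(O)c(O)cc2[C@H](c2ccc(C(=O)O)oc2=O)[C@H]1C(=O)O | target

**Count**
Total steps: 6. Longest linear sequence: 5 (3/4 → 7 → 10 → 11 → 13 → 14; the branch 1 → 2 joins at step 3).

**Steps most likely to fail, with fallbacks**

Step 3 (dearomative asymmetric arylation). The risks are aryllithium attack on an ester carbonyl, no addition at all, or low ee because the ortho-OMOM group competes with the chiral diether for lithium. The fallback moves both chemoselectivity and stereocontrol into a covalently bound Meyers oxazoline auxiliary. It sets out from 3 and returns to the route at 11.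
- Stobbe condensation of 3 with di-tert-butyl succinate (KOt-Bu, t-BuOH/THF), with the second aldehyde closing the ring by aldol condensation, gives 3-(tert-butoxycarbonyl)-6,7-dimethoxy-2-naphthoic acid F1.
- EDC/HOBt coupling with (S)-tert-leucinol gives the hydroxy amide F2, and DAST cyclodehydration gives the (4S)-4-tert-butyl-oxazoline F3.
- Aryllithium 8 (made from 2 as in step 3; THF, −78 °C) adds at C1 under chelation to the oxazoline nitrogen, which also keeps it off the ester carbonyl; protonation and base equilibration give the trans adduct F4.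
- Hot 4 M HCl/dioxane hydrolyses the oxazoline and removes the tert-butyl and MOM groups in one operation, giving 11.
- (R)-tert-Leucinol is used instead if the auxiliary steers to the other face.

Step 5 (intradiol cleavage and lactonisation). The risks are over-oxidation, tautomerisation of the oxidised catechol toward a quinone methide (which would aromatise the dihydronaphthalene), or butenolide formation instead of the pyranone. The fallback splits the one-pot oxidation into two controlled stages with isolated intermediates and no iron. It sets out from 11 and returns at 13.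
- NaIO4 (aq. MeCN, 0 °C) gives the o-quinone F5.
- mCPBA (CH2Cl2, 0 °C) inserts oxygen between the two carbonyls (Baeyer–Villiger type) to give the seven-membered muconic anhydride F6.
- Aqueous TFA (50 °C) opens F6 to 12 and lactonises it to 13.

Step 6 (final demethylation). The risk is that the polar triacid complexes or decomposes with BBr3, or that the product is lost on isolation. The fallback masks the acids first. It sets out from 13 and returns at 14.
- TMSCHN2 (MeOH/toluene) gives the trimethyl ester F7.
- BBr3 (CH2Cl2, −78 → −20 °C), now on a soluble neutral substrate, gives the catechol trimethyl ester F8.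
- Acid hydrolysis (3 M HCl/dioxane, 70 °C, Ar), chosen because base would open the pyranone and air-oxidise the catechol, gives 14.

**Further compounds**
F1 | step 3 | 3-(tert-butoxycarbonyl)-6,7-dimethoxy-2-naphthoic acid | CC(C)(C)OC(=O)c1cc2cc(OC)c(OC)cc2cc1C(=O)O
F2 | step 3 | tert-butyl 3-{[(2S)-1-hydroxy-3,3-dimethylbutan-2-yl]carbamoyl}-6,7-dimethoxy-2-naphthoate | CC(C)(C)OC(=O)c1cc2cc(OC)c(OC)cc2cc1C(=O)N[C@@H](C(C)(C)C)CO
F3 | step 3 | tert-butyl 3-[(4S)-4-tert-butyl-4,5-dihydro-1,3-oxazol-2-yl]-6,7-dimethoxy-2-naphthoate | CC(C)(C)OC(=O)c1cc2cc(OC)c(OC)cc2cc1C3=N[C@@H](C(C)(C)C)CO3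
F4 | step 3 | tert-butyl (1R,2R)-2-[(4S)-4-tert-butyl-4,5-dihydro-1,3-oxazol-2-yl]-1-[4-methoxy-2,3-bis(methoxymethoxy)phenyl]-6,7-dimethoxy-1,2-dihydronaphthalene-3-carboxylate | CC(C)(C)OC(=O)C1=Cc2cc(OC)c(OC)cc2[C@H](c2ccc(OC)c(OCOC)c2OCOC)[C@H]1C3=N[C@@H](C(C)(C)C)CO3
F5 | step 5 | (1R,2R)-6,7-dimethoxy-1-(4-methoxy-5,6-dioxocyclohexa-1,3-dien-1-yl)-1,2-dihydronaphthalene-2,3-dicarboxylic acid | O=C(O)C1=Cc2cc(OC)c(OC)cc2[C@H](C2=CC=C(OC)C(=O)C2=O)[C@H]1C(=O)O
F6 | step 5 | (1R,2R)-6,7-dimethoxy-1-(6-methoxy-2,7-dioxo-2,7-dihydrooxepin-3-yl)-1,2-dihydronaphthalene-2,3-dicarboxylic acid | O=C(O)C1=Cc2cc(OC)c(OC)cc2[C@H](C2=CC=C(OC)C(=O)OC2=O)[C@H]1C(=O)O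
F7 | step 6 | dimethyl (1R,2R)-6,7-dimethoxy-1-[6-(methoxycarbonyl)-2-oxo-2H-pyran-3-yl]-1,2-dihydronaphthalene-2,3-dicarboxylate | COC(=O)C1=Cc2cc(OC)c(OC)cc2[C@H](c2ccc(C(=O)OC)oc2=O)[C@H]1C(=O)OC
F8 | step 6 | dimethyl (1R,2R)-6,7-dihydroxy-1-[6-(methoxycarbonyl)-2-oxo-2H-pyran-3-yl]-1,2-dihydronaphthalene-2,3-dicarboxylate | COC(=O)C1=Cc2cc(O)c(O)cc2[C@H](c2ccc(C(=O)OC)oc2=O)[C@H]1C(=O)OC
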